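Remark: "prenyl" stands for 3-methylbut-2-en-1-yl and TBS for tert-butyldimethylsilyl. Compounds 1, 2, 6, 9, 10 and 15 are taken to be commercial. Where a step consumes two molecules of the same compound, the second molecule is also entered on the line of reagents that add atoms.

## Analysis of the target

The target 22 is a flavanone: benzo ring A is fused to dihydropyran-4-one ring C, which carries the 4-hydroxyphenyl ring B at C2. Ring A is pentasubstituted, with O1 on C8a, the ketone carbon C4 on C4a, a free hydroxyl on C7 and prenyl groups on C6 and C8, so that only C5 bears hydrogen. C2 is the only stereocentre; it is S, a benzylic ether carbon β to the C4 carbonyl, and it has no neighbouring stereocentre to lean on. That position makes it labile: base can open ring C by β-elimination of the C8a phenoxide from the C3 enolate, and the free 4'-hydroxyl makes this easier, so the free ketone should never meet base. The two prenyl groups flank the C7 phenol, which excludes hydrogenolysis and strong acid (cyclisation to dimethylchromans) and calls for fluoride-labile protection of both phenols. The difficulty is therefore not skeletal size but two things: setting one isolated, epimerisable stereocentre with full fidelity, and placing two C-prenyl groups regioselectively on a resorcinol ring. The route rests on one feature: C4 is an aryl ketone carbon bonded to C4a, and C3 is a plain methylene next to C2. If C4 is carried as a 1,3-dithiane, its carbanion can displace a leaving group on C3 and close ring C without touching any bond to C2 and without a ketone being present in the basic step.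

## Retrosynthetic reasoning

**22 ⇒ 21 (protecting groups).** The last operation only frees the two phenols. Both are carried as TBS ethers, so one buffered fluoride treatment removes them without acid strong enough to cyclise a prenyl group onto O7 and without base that would open ring C. An acetal-type group on O7 was not chosen: its removal needs acid next to two prenyl groups, and it would be at risk under the thiol/Lewis acid conditions used earlier.

**21 ⇒ 20 (C4 carbonyl).** The ketone is traced back to a spiro-1,3-dithiane at C4. The forward unmasking must not oxidise two trisubstituted olefins and must not be strongly basic, which points to alkylative hydrolysis buffered by an insoluble carbonate.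

**20 ⇒ 18 via 19 (C3–C4, the strategic cut).** Ring C could be cut at O1–C2, O1–C8a, C2–C3 or C3–C4.
- An O1–C2 closure of the oxa-Michael type is reversible and would set C2 under conditions that also racemise it.
- Only the C3–C4 cut leaves the stereocentre as a bystander that already holds O1 and ring B, and lets C4 stay masked.
- The polarity is inverted: C4 is the nucleophile (lithiated dithiane 19) and C3 the electrophile (primary tosylate in 18).
- The forward reaction has to deprotonate only the dithiane C–H and then substitute at C3 faster than it eliminates.
- What is gained is ring C and the C3–C4 bond in one step, from a precursor whose stereocentre was fixed earlier.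

**18 ⇒ 17 ⇒ 16 ⇒ 14 + 15 (functional group changes).** The tosylate comes from primary alcohol 17, the alcohol from ester 16, and the dithiane from aldehyde 14 and dithiol 15. C3 thus arrives as the carboxyl carbon of an α-aryloxy arylacetate and C4 as a formyl carbon. The forward steps must avoid base while the ester is present, because the α-hydrogen of 14 and 16 is acidic.

**14 ⇒ 8 + 13 (O1–C2 in the open chain).** The aryl ether bond is formed here as an SN2 reaction of phenol 8 on the activated hydroxyl of 13, with inversion. S-configured 13 therefore gives R-configured 14, which becomes 2S in the flavanone only through the priority change at ring closure. The ester beside the reacting carbon is deliberate: it disfavours ionisation, which a 4-silyloxybenzylic alcohol would otherwise undergo, and it later supplies C3.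

**13 ⇒ 12 ⇒ 9 + 10 via 11 (the stereocentre).** The carbinol centre comes from enantioselective transfer hydrogenation of α-keto ester 12. Ester 12 comes from acylation of the aryl Grignard reagent 11, made from 9, with oxalate 10. This sets the configuration catalytically and avoids a resolution.

**8 ⇒ 7 ⇒ 5 ⇒ 3 ⇒ 1 + 2, with 6 (ring A).** Silyl ether 8 comes from selective protection of the non-chelated 4-hydroxyl of 7. The prenyl groups of 7 are made from the allyl groups of 5 by cross-metathesis with two molecules of 6. The allyl groups are placed by a double Claisen rearrangement of bis-allyl ether 3, which can only deliver them to the two positions ortho and para to the oxygens. Ether 3 comes from aldehyde 1 and two molecules of 2, and 1 already contains C4, O1 and O7 in the right pattern.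

## Alternatives that were turned down

**Alternative 1: ring A and ring C by alkyne cyclotrimerisation.**
- Disconnection: ring A is cut at C4a–C8a, C5–C6 and C7–C8. The precursors are the tethered diyne A2, which holds the ethynyl ketone (C5, C4a), C4, C3, the C2 stereocentre, O1 and a prenylated ynol ether (C8a, C8), and the prenylated siloxyalkyne A3 (C6, C7).
- Key step: a [2+2+2] cycloaddition of A2 with A3, catalysed by RhCl(PPh3)3 or CpCo(CO)2, would give the protected flavanone A1 and close rings A and C together.
- For it: it is the most convergent plan. All five substituents of ring A are assembled in one step, and no arene has to be C-prenylated. On these points it is stronger than the chosen route.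
- Against it:
  - Only the electronic difference between the two ends of A3 decides whether its oxygenated carbon becomes C7 or C6, so a regioisomeric arene is a real prospect.
  - A2 has a β-alkynyloxy ketone; enolisation at C3 can expel the ynolate and destroy C2.
  - Ynol ethers of secondary benzylic alcohols are thermally fragile.
  - Each prenyl group is a skipped enyne that can enter the metallacycle.
  - A2 and A3 each need several steps with sensitive functionality.
- Comparison: the chosen strategy gives up convergence. In return the regiochemistry of ring A is fixed by a commercial arene, and the ring closure has only one competing pathway.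

**Alternative 2: stereoretentive closure of ring C by aryl–oxygen coupling.**
- Disconnection: O1–C8a. The precursor is the bromo diol A5, with S configuration at the carbinol that becomes C2.
- Key step: an intramolecular C–O coupling, catalysed by Pd(OAc)2 with a bulky biarylphosphine or by CuI with a diamine ligand, would give flavan-4-ol A4. Oxidation at C4 and deprotection would follow.
- For it: the C2–O bond is never broken, so the configuration set by a standard asymmetric carbonyl reduction is retained. No carbanion is involved, and C4 stays an alcohol during closure. On the security of C2 this plan is at least as strong as the chosen one, which needs an SN2 inversion at a benzylic centre.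
- Against it:
  - The bromide lies between the C8 prenyl group and the carbinol side chain on an electron-rich ring, so both oxidative addition to zerovalent palladium and C–O reductive elimination are slow.
  - A secondary benzylic alkoxide on palladium can undergo β-hydride elimination, which oxidises the C2 carbinol and reduces the C–Br bond.
  - The prenyl olefins can insert into the arylpalladium bond.
  - The oxygen that the chosen route buys at C8a has to be replaced by bromine, which lengthens the ring A synthesis.
  - The acetal on O7 must be removed with acid beside two prenyl groups.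
- Comparison: the chosen strategy offers a shorter ring A synthesis and a metal-free closure in which the olefins are inert.

**Alternative 3: stereoconvergent acetal-to-ketone rearrangement forming C2–C3.**
- Disconnection: C2–C3. The precursor is the racemic 4-methylene-1,3-benzodioxine A7.
- Key step: a chiral Brønsted acid would ionise the acetal carbon of A7. The resulting oxocarbenium ion, paired with the chiral anion, would be attacked by the tethered enol carbon to give A6, which is the same compound as 21.
- For it: it is the shortest plan. It is catalytic in chirality, needs no enantiopure building block and uses both enantiomers of A7. In step and atom economy it is stronger than the chosen route.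
- Against it:
  - Enantiocontrol depends on a contact ion pair, but the cation is strongly stabilised by the 4-silyloxyphenyl group, so it is long-lived and loosely paired.
  - The same acid can reopen ring C of A6 by reversible elimination of the phenol, which would erode the configuration after it is set.
  - Prenyl olefins and aryl silyl ethers would sit in a strongly acidic medium.
  - This type of rearrangement has not been shown to give flavanones enantioselectively, so the sense and level of induction cannot be predicted.
- Comparison: the chosen strategy is longer. In return the configuration comes from a well-understood ketone reduction and an SN2 inversion, and ring closure cannot alter C2.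

Key step: step 11

## Route

Step 1
Reactants: 1 2,4-dihydroxybenzaldehyde; 2 allyl bromide
Product: 3 2,4-bis(allyloxy)benzaldehyde
Conditions: 2 (2.5 equiv), K2CO3 (3 equiv), DMF, 60 °C
Reagents that add atoms: allyl bromide (second molecule of 2), C=CCBr
Why: Double Williamson O-alkylation in which each phenoxide takes up one molecule of 2; the chelated 2-hydroxyl reacts more slowly than the 4-hydroxyl but should be fully alkylated with excess 2 in warm DMF.

Step 2
Reactants: 3 2,4-bis(allyloxy)benzaldehyde
Product: 5 3,5-diallyl-2,4-dihydroxybenzaldehyde, via mono-rearranged allyl ether 4 (not isolated)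
Conditions: PhNEt2, 200 °C
Reagents that add atoms: none
Why: Two aromatic Claisen rearrangements; C1 carries the formyl group and C6 is meta to both oxygens, so C3 and C5 are the only termini open to the two allyl groups (by ortho shift, or ortho shift followed by Cope shift to the para position). Intermediate 4 is drawn for migration from O2 to C3 first; the other order converges on the same product 5.

Step 3
Reactants: 5 3,5-diallyl-2,4-dihydroxybenzaldehyde; 6 2-methylbut-2-ene
Product: 7 2,4-dihydroxy-3,5-bis(3-methylbut-2-enyl)benzaldehyde
Conditions: RuCl2(=CHPh)(PCy3)(H2IMes) (second-generation Grubbs catalyst, 5 mol %), 6 in large excess, CH2Cl2, 40 °C, sealed tube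
Reagents that add atoms: 2-methylbut-2-ene (second molecule of 6), CC=C(C)C
Why: Olefin cross-metathesis of each terminal allyl group with one molecule of 6 transfers an isopropylidene unit and releases propene; the reaction tolerates free phenols and aldehydes, and the excess of 6 should suppress homodimerisation.

Step 4
Reactants: 7 2,4-dihydroxy-3,5-bis(3-methylbut-2-enyl)benzaldehyde
Product: 8 4-(tert-butyldimethylsilyloxy)-2-hydroxy-3,5-bis(3-methylbut-2-enyl)benzaldehyde
Conditions: TBSCl (1.05 equiv), imidazole, DMF, 0 °C
Reagents that add atoms: tert-butyldimethylsilyl chloride, CC(C)(C)[Si](C)(C)Cl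
Why: Selective silylation; the 4-hydroxyl para to the formyl group is the more acidic and is free, while the 2-hydroxyl is held in a hydrogen bond to the aldehyde and should stay unprotected.

Step 5
Reactants: 9 (4-bromophenoxy)(tert-butyl)dimethylsilane; 10 diethyl oxalate
Product: 12 ethyl 2-[4-(tert-butyldimethylsilyloxy)phenyl]-2-oxoacetate, via arylmagnesium bromide 11 (not isolated)
Conditions: Mg, THF, reflux; then added to 10 (2 equiv), THF, −78 °C; aq. NH4Cl
Reagents that add atoms: none
Why: Grignard formation and acylation by an oxalate diester; inverse addition at low temperature should stop at the keto ester because the tetrahedral magnesium alkoxide does not collapse until work-up.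

Step 6
Reactants: 12 ethyl 2-[4-(tert-butyldimethylsilyloxy)phenyl]-2-oxoacetate
Product: 13 ethyl (2S)-2-hydroxy-2-[4-(tert-butyldimethylsilyloxy)phenyl]acetate
Conditions: RuCl[(R,R)-TsDPEN](p-cymene) (1 mol %), HCO2H/Et3N (5:2), DMF, 25 °C
Reagents that add atoms: none
Why: Noyori asymmetric transfer hydrogenation of an aryl α-keto ester; the catalyst recognises the aryl group as in aryl alkyl ketones, so the (R,R) ligand should deliver hydride to the face that gives the S alcohol (S because the ester outranks the aryl group). This assignment is by analogy and is to be confirmed on 13.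

Step 7
Reactants: 8 4-(tert-butyldimethylsilyloxy)-2-hydroxy-3,5-bis(3-methylbut-2-enyl)benzaldehyde; 13 ethyl (2S)-2-hydroxy-2-[4-(tert-butyldimethylsilyloxy)phenyl]acetate
Product: 14 ethyl (2R)-2-[5-(tert-butyldimethylsilyloxy)-2-formyl-4,6-bis(3-methylbut-2-enyl)phenoxy]-2-[4-(tert-butyldimethylsilyloxy)phenyl]acetate
Conditions: PPh3, i-PrO2CN=NCO2i-Pr, toluene (concentrated), 0 °C → rt
Reagents that add atoms: none
Why: Mitsunobu etherification; the phenol is acidified by its ortho formyl group, and the phenoxide displaces the oxyphosphonium group of 13 by SN2 with inversion, which sets the R configuration. The adjacent ester disfavours ionisation of the benzylic centre, so the configuration should be transferred cleanly.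

Step 8
Reactants: 14 ethyl (2R)-2-[5-(tert-butyldimethylsilyloxy)-2-formyl-4,6-bis(3-methylbut-2-enyl)phenoxy]-2-[4-(tert-butyldimethylsilyloxy)phenyl]acetate; 15 propane-1,3-dithiol
Product: 16 ethyl (2R)-2-[5-(tert-butyldimethylsilyloxy)-2-(1,3-dithian-2-yl)-4,6-bis(3-methylbut-2-enyl)phenoxy]-2-[4-(tert-butyldimethylsilyloxy)phenyl]acetate
Conditions: BF3·OEt2 (0.3 equiv), CH2Cl2, −20 → 0 °C
Reagents that add atoms: none
Why: Lewis-acid-catalysed dithioacetalisation of the aldehyde through a thionium ion stabilised by the para oxygen; substoichiometric acid at low temperature should spare the aryl silyl ethers and the olefins. The conditions are not basic, so the α-stereocentre is not at risk.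

Step 9
Reactants: 16 ethyl (2R)-2-[5-(tert-butyldimethylsilyloxy)-2-(1,3-dithian-2-yl)-4,6-bis(3-methylbut-2-enyl)phenoxy]-2-[4-(tert-butyldimethylsilyloxy)phenyl]acetate
Product: 17 (2R)-2-[5-(tert-butyldimethylsilyloxy)-2-(1,3-dithian-2-yl)-4,6-bis(3-methylbut-2-enyl)phenoxy]-2-[4-(tert-butyldimethylsilyloxy)phenyl]ethan-1-ol
Conditions: i-Bu2AlH (3 equiv), CH2Cl2, −78 → −20 °C; aq. potassium sodium tartrate
Reagents that add atoms: none
Why: Ester reduction to the primary alcohol by a Lewis-acidic, non-basic hydride, chosen so that the acidic α-hydrogen is not removed before reduction; dithiane, silyl ethers and olefins are inert.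

Step 10
Reactants: 17 (2R)-2-[5-(tert-butyldimethylsilyloxy)-2-(1,3-dithian-2-yl)-4,6-bis(3-methylbut-2-enyl)phenoxy]-2-[4-(tert-butyldimethylsilyloxy)phenyl]ethan-1-ol
Product: 18 (2R)-2-[5-(tert-butyldimethylsilyloxy)-2-(1,3-dithian-2-yl)-4,6-bis(3-methylbut-2-enyl)phenoxy]-2-[4-(tert-butyldimethylsilyloxy)phenyl]ethyl 4-toluenesulfonate
Conditions: TsCl, Et3N, DMAP (cat.), CH2Cl2, 0 °C
Reagents that add atoms: 4-toluenesulfonyl chloride, Cc1ccc(cc1)S(Cl)(=O)=O
Why: Sulfonylation of the only free hydroxyl, a primary alcohol; the stereocentre is not involved. The product should be used without long storage.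

Step 11
Reactants: 18 (2R)-2-[5-(tert-butyldimethylsilyloxy)-2-(1,3-dithian-2-yl)-4,6-bis(3-methylbut-2-enyl)phenoxy]-2-[4-(tert-butyldimethylsilyloxy)phenyl]ethyl 4-toluenesulfonate
Product: 20 (2S)-7,4'-bis(tert-butyldimethylsilyloxy)-6,8-diprenylflavanone 4-(propane-1,3-diyl dithioketal), via lithiated dithiane 19 (not isolated)
Conditions: n-BuLi (1.05 equiv), THF (0.02 M), −78 °C, then → 0 °C
Reagents that add atoms: none
Why: n-BuLi removes the dithiane C–H of 18, by far the most acidic proton present because the carbanion is stabilised by two sulfur atoms, whereas the benzylic ether C2–H and the tolyl protons are many pK units weaker and should not be touched at −78 °C by one equivalent of base. On warming, the carbanion carbon of 19 (the future C4) attacks C3 from the back and expels tosylate in an SN2 step; this is the intramolecular form of the Corey–Seebach alkylation of 2-lithio-1,3-dithianes, a known way to make cyclic ketone equivalents. Ring C closes in the 6-exo-tet mode, the ring being C4, C4a, C8a, O1, C2 and C3 with the leaving oxygen outside it. No stereocentre is created: the spiro carbon C4 carries two equivalent sulfur arms, and C2 keeps its configuration because none of its bonds takes part (the descriptor changes from R to S only because C3, once it is no longer oxygenated, ranks below the aryl group). The selectivity required is substitution over elimination, since the carbanion could also reach the C2–H through a six-membered transition state; a soft, delocalised carbanion, a primary sulfonate and low temperature should favour substitution. The sulfur-stabilised carbanion is pyramidal and does not depend on conjugation with ring A, so its lone pair can lie in the ring plane and point at C3, which is the geometry of the product. Because C4 remains a dithioketal, no enolate can form at C3 and O1 cannot be expelled from C2 during this basic step. High dilution should keep intermolecular alkylation down.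

Step 12
Reactants: 20 (2S)-7,4'-bis(tert-butyldimethylsilyloxy)-6,8-diprenylflavanone 4-(propane-1,3-diyl dithioketal)
Product: 21 (2S)-7,4'-bis(tert-butyldimethylsilyloxy)-6,8-diprenylflavanone
Conditions: MeI (excess), CaCO3, MeCN/H2O (9:1), 45 °C, dark
Reagents that add atoms: water, O
Why: Alkylative hydrolysis of a dithioketal; S-methylation turns one sulfur into a leaving group, the thionium ion (stabilised by the para oxygen O7) is captured by water, and CaCO3 takes up the acid. The olefins and silyl ethers are inert to MeI, and the medium is too weakly basic to enolise the new ketone.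

Step 13
Reactants: 21 (2S)-7,4'-bis(tert-butyldimethylsilyloxy)-6,8-diprenylflavanone
Product: 22 (2S)-7,4'-dihydroxy-6,8-diprenylflavanone (target)
Conditions: HF·pyridine, pyridine, THF, 0 °C → rt
Reagents that add atoms: none
Why: Fluoride cleavage of both aryl silyl ethers under buffered, weakly acidic conditions; there is no base to open ring C at C2 and no acid strong enough to cyclise a prenyl group onto the C7 phenol.

## Compound list

1 | 2,4-dihydroxybenzaldehyde | O=Cc1ccc(O)cc1O | starting material
2 | allyl bromide | C=CCBr | starting material
3 | 2,4-bis(allyloxy)benzaldehyde | O=Cc1ccc(OCC=C)cc1OCC=C | intermediate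
4 | 3-allyl-4-(allyloxy)-2-hydroxybenzaldehyde | O=Cc1ccc(OCC=C)c(CC=C)c1O | intermediate
5 | 3,5-diallyl-2,4-dihydroxybenzaldehyde | O=Cc1cc(CC=C)c(O)c(CC=C)c1O | intermediate
6 | 2-methylbut-2-ene | CC=C(C)C | starting material
7 | 2,4-dihydroxy-3,5-bis(3-methylbut-2-enyl)benzaldehyde | O=Cc1cc(CC=C(C)C)c(O)c(CC=C(C)C)c1O | intermediate
8 | 4-(tert-butyldimethylsilyloxy)-2-hydroxy-3,5-bis(3-methylbut-2-enyl)benzaldehyde | O=Cc1cc(CC=C(C)C)c(O[Si](C)(C)C(C)(C)C)c(CC=C(C)C)c1O | intermediate
9 | (4-bromophenoxy)(tert-butyl)dimethylsilane | CC(C)(C)[Si](C)(C)Oc1ccc(Br)cc1 | starting material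
10 | diethyl oxalate | CCOC(=O)C(=O)OCC | starting material
11 | 4-(tert-butyldimethylsilyloxy)phenylmagnesium bromide | CC(C)(C)[Si](C)(C)Oc1ccc([Mg]Br)cc1 | intermediate
12 | ethyl 2-[4-(tert-butyldimethylsilyloxy)phenyl]-2-oxoacetate | CCOC(=O)C(=O)c1ccc(O[Si](C)(C)C(C)(C)C)cc1 | intermediate
13 | ethyl (2S)-2-hydroxy-2-[4-(tert-butyldimethylsilyloxy)phenyl]acetate | O[C@H](C(=O)OCC)c1ccc(O[Si](C)(C)C(C)(C)C)cc1 | intermediate
14 | ethyl (2R)-2-[5-(tert-butyldimethylsilyloxy)-2-formyl-4,6-bis(3-methylbut-2-enyl)phenoxy]-2-[4-(tert-butyldimethylsilyloxy)phenyl]acetate | O=Cc1cc(CC=C(C)C)c(O[Si](C)(C)C(C)(C)C)c(CC=C(C)C)c1O[C@H](c1ccc(O[Si](C)(C)C(C)(C)C)cc1)C(=O)OCC | intermediate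
15 | propane-1,3-dithiol | SCCCS | starting material
16 | ethyl (2R)-2-[5-(tert-butyldimethylsilyloxy)-2-(1,3-dithian-2-yl)-4,6-bis(3-methylbut-2-enyl)phenoxy]-2-[4-(tert-butyldimethylsilyloxy)phenyl]acetate | S1CCCSC1c1cc(CC=C(C)C)c(O[Si](C)(C)C(C)(C)C)c(CC=C(C)C)c1O[C@H](c1ccc(O[Si](C)(C)C(C)(C)C)cc1)C(=O)OCC | intermediate
17 | (2R)-2-[5-(tert-butyldimethylsilyloxy)-2-(1,3-dithian-2-yl)-4,6-bis(3-methylbut-2-enyl)phenoxy]-2-[4-(tert-butyldimethylsilyloxy)phenyl]ethan-1-ol | S1CCCSC1c1cc(CC=C(C)C)c(O[Si](C)(C)C(C)(C)C)c(CC=C(C)C)c1O[C@H](c1ccc(O[Si](C)(C)C(C)(C)C)cc1)CO | intermediate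
18 | (2R)-2-[5-(tert-butyldimethylsilyloxy)-2-(1,3-dithian-2-yl)-4,6-bis(3-methylbut-2-enyl)phenoxy]-2-[4-(tert-butyldimethylsilyloxy)phenyl]ethyl 4-toluenesulfonate | S1CCCSC1c1cc(CC=C(C)C)c(O[Si](C)(C)C(C)(C)C)c(CC=C(C)C)c1O[C@H](c1ccc(O[Si](C)(C)C(C)(C)C)cc1)COS(=O)(=O)c1ccc(C)cc1 | intermediate
19 | 2-lithio derivative of 18 (lithium on the dithiane carbon) | [Li]C1(SCCCS1)c1cc(CC=C(C)C)c(O[Si](C)(C)C(C)(C)C)c(CC=C(C)C)c1O[C@H](c1ccc(O[Si](C)(C)C(C)(C)C)cc1)COS(=O)(=O)c1ccc(C)cc1 | intermediate
20 | (2S)-7,4'-bis(tert-butyldimethylsilyloxy)-6,8-diprenylflavanone 4-(propane-1,3-diyl dithioketal) | CC(C)=CCc1cc2c(c(CC=C(C)C)c1O[Si](C)(C)C(C)(C)C)O[C@H](c1ccc(O[Si](C)(C)C(C)(C)C)cc1)CC21SCCCS1 | intermediate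
21 | (2S)-7,4'-bis(tert-butyldimethylsilyloxy)-6,8-diprenylflavanone | CC(C)=CCc1cc2c(c(CC=C(C)C)c1O[Si](C)(C)C(C)(C)C)O[C@H](c1ccc(O[Si](C)(C)C(C)(C)C)cc1)CC2=O | intermediate
22 | (2S)-7,4'-dihydroxy-6,8-diprenylflavanone | CC(C)=CCc1cc2c(c(CC=C(C)C)c1O)O[C@H](c1ccc(O)cc1)CC2=O | target

## Step count and least certain steps

Total steps: 13.
Longest linear sequence: 11 steps (steps 1, 2, 3, 4, 7, 8, 9, 10, 11, 12, 13, from 1 to 22). Steps 5 and 6 form the second branch, which joins at step 7.

**Step 11 (key step).** The most likely failure is elimination in place of substitution. The lithiated carbon can abstract the C2–H through a six-membered transition state with loss of tosylate, or the anion can simply be quenched by that proton. Substitution at C3 is also slowed by β-branching and by the β-oxygen, which gives these pathways and intermolecular alkylation more time. Fallback: set out from 18 and remove the dithiane with MeI and CaCO3 in aqueous MeCN to give (2R)-2-[5-(tert-butyldimethylsilyloxy)-2-formyl-4,6-bis(3-methylbut-2-enyl)phenoxy]-2-[4-(tert-butyldimethylsilyloxy)phenyl]ethyl 4-toluenesulfonate F1. F1 is then closed by N-heterocyclic carbene catalysis (thiazolium or triazolium precatalyst with an amine base). The aldehyde becomes a neutral Breslow enaminol, which displaces the tosylate at C3 and collapses to the ketone, so the route is rejoined at 21. This keeps the C3–C4 bond formation but replaces the lithium carbanion by a non-basic acyl anion equivalent. Its price is that the ketone is formed in the presence of amine base, so the configuration at C2 would have to be checked.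

**Step 7.** The most likely failure is slow displacement at the activated alcohol, because the phenoxide of 8 is flanked by the formyl and prenyl groups. Slow displacement allows alkylation of the hydrazide by-product and partial loss of configuration by ionisation at the benzylic carbon. Fallback: separate activation from displacement. Set out from 13 and convert it with MsCl and Et3N, with retention, into ethyl (2S)-2-(methanesulfonyloxy)-2-[4-(tert-butyldimethylsilyloxy)phenyl]acetate F2. F2 is then displaced with inversion by the potassium phenoxide of 8, preformed with one equivalent of KN(SiMe3)2 in DMF at 0 °C, to come back at 14. No excess base is present, so neither the sulfonate nor the product ester should be enolised.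

**Step 12.** The most likely failure is sluggish S-methylation at the hindered spiro dithioketal. The prolonged heating then needed gives the liberated ketone time to begin epimerising at C2 by ring opening, or a silyl ether time to be lost. Fallback: unmask in two stages through a change of oxidation state at sulfur. Set out from 20 and oxidise one sulfur with NaIO4 in aqueous MeOH/THF at 0 °C, which leaves the olefins alone, to give (2S)-7,4'-bis(tert-butyldimethylsilyloxy)-6,8-diprenylflavanone 4-(propane-1,3-diyl dithioketal) S-monoxide F3 as a mixture of sulfoxide diastereomers. The monosulfoxide should hydrolyse under mild acid catalysis in wet MeCN at 0 °C, far more readily than the parent dithioketal, and the route is rejoined at 21.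

**Step 8.** The most likely failure is acid-mediated damage while a hindered, electron-rich aldehyde reacts slowly: loss of an aryl silyl ether, or Markovnikov addition of the thiol across a prenyl olefin. Fallback: change the order of events. Set out from 8, whose free ortho hydroxyl assists ionisation so that a milder catalyst such as MgBr2·OEt2 should suffice, and convert it with 15 into 5-(tert-butyldimethylsilyloxy)-2-(1,3-dithian-2-yl)-4,6-bis(3-methylbut-2-enyl)phenol F4. Mitsunobu etherification of F4 with 13 then comes back at 16. The price is a more hindered and less acidic phenol in the etherification.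

**Step 2.** The most likely failure is an incomplete second migration, or cyclisation of an ortho-allylphenol onto its own olefin at 200 °C, which would drain material. Fallback: set out from 1 and alkylate it directly at C3 and C5 with 3-methylbut-2-enyl bromide in aqueous KOH, which comes back at 7 in one step and makes no new compound. It is short and uses cheap materials, but competing O-alkylation and mono-alkylation are to be expected.

## Further compounds

F1 | step 11 | (2R)-2-[5-(tert-butyldimethylsilyloxy)-2-formyl-4,6-bis(3-methylbut-2-enyl)phenoxy]-2-[4-(tert-butyldimethylsilyloxy)phenyl]ethyl 4-toluenesulfonate | O=Cc1cc(CC=C(C)C)c(O[Si](C)(C)C(C)(C)C)c(CC=C(C)C)c1O[C@H](c1ccc(O[Si](C)(C)C(C)(C)C)cc1)COS(=O)(=O)c1ccc(C)cc1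
F2 | step 7 | ethyl (2S)-2-(methanesulfonyloxy)-2-[4-(tert-butyldimethylsilyloxy)phenyl]acetate | CS(=O)(=O)O[C@H](C(=O)OCC)c1ccc(O[Si](C)(C)C(C)(C)C)cc1
F3 | step 12 | (2S)-7,4'-bis(tert-butyldimethylsilyloxy)-6,8-diprenylflavanone 4-(propane-1,3-diyl dithioketal) S-monoxide (mixture of sulfoxide diastereomers) | CC(C)=CCc1cc2c(c(CC=C(C)C)c1O[Si](C)(C)C(C)(C)C)O[C@H](c1ccc(O[Si](C)(C)C(C)(C)C)cc1)CC21SCCCS1=O
F4 | step 8 | 5-(tert-butyldimethylsilyloxy)-2-(1,3-dithian-2-yl)-4,6-bis(3-methylbut-2-enyl)phenol | S1CCCSC1c1cc(CC=C(C)C)c(O[Si](C)(C)C(C)(C)C)c(CC=C(C)C)c1O
F0 | step 2 | none | none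
A1 | alternative 1 | (2S)-7-(triisopropylsilyloxy)-4'-(tert-butyldimethylsilyloxy)-6,8-diprenylflavanone | CC(C)=CCc1cc2c(c(CC=C(C)C)c1O[Si](C(C)C)(C(C)C)C(C)C)O[C@H](c1ccc(O[Si](C)(C)C(C)(C)C)cc1)CC2=O
A2 | alternative 1 | (5S)-5-[4-(tert-butyldimethylsilyloxy)phenyl]-5-[(5-methylhex-4-en-1-yn-1-yl)oxy]pent-1-yn-3-one | C#CC(=O)C[C@@H](c1ccc(O[Si](C)(C)C(C)(C)C)cc1)OC#CCC=C(C)C
A3 | alternative 1 | triisopropyl[(5-methylhex-4-en-1-yn-1-yl)oxy]silane | CC(C)=CCC#CO[Si](C(C)C)(C(C)C)C(C)C
A4 | alternative 2 | (2S)-7-(methoxymethoxy)-4'-(tert-butyldimethylsilyloxy)-6,8-diprenylflavan-4-ol (either C4 epimer) | CC(C)=CCc1cc2c(c(CC=C(C)C)c1OCOC)O[C@H](c1ccc(O[Si](C)(C)C(C)(C)C)cc1)CC2O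
A5 | alternative 2 | (3S)-1-[2-bromo-4-(methoxymethoxy)-3,5-bis(3-methylbut-2-enyl)phenyl]-3-[4-(tert-butyldimethylsilyloxy)phenyl]propane-1,3-diol (either C1 epimer) | CC(C)=CCc1cc(C(O)C[C@H](O)c2ccc(O[Si](C)(C)C(C)(C)C)cc2)c(Br)c(CC=C(C)C)c1OCOC
A6 | alternative 3 | (2S)-7,4'-bis(tert-butyldimethylsilyloxy)-6,8-diprenylflavanone | CC(C)=CCc1cc2c(c(CC=C(C)C)c1O[Si](C)(C)C(C)(C)C)O[C@H](c1ccc(O[Si](C)(C)C(C)(C)C)cc1)CC2=O
A7 | alternative 3 | racemic 7-(tert-butyldimethylsilyloxy)-2-[4-(tert-butyldimethylsilyloxy)phenyl]-4-methylene-6,8-bis(3-methylbut-2-enyl)-4H-1,3-benzodioxine | C=C1OC(c2ccc(O[Si](C)(C)C(C)(C)C)cc2)Oc2c1cc(CC=C(C)C)c(O[Si](C)(C)C(C)(C)C)c2CC=C(C)C
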